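**Plan**
- Retrosynthesis: cut the angelate ester (C3–O) and the aryl ether (C11–O) to reach drimane-3α,8α,11-triol, take the C3 oxygen back to a C2=C3 alkene, then cut C1–C2 (ring A), C9–C10 (ring B) and C8–O in one operation.
- This leaves an open-chain 1,5-enyne: the alkyne C2≡C3 sits on the gem-dimethyl carbon C4, the isopropenyl group C10(CH3)=C1H2 sits on C5, and C5 also carries C6–C7–C8(CH3)=C9–C11H2–OCO2t-Bu.
- Enabling feature: ring A has the quaternary C4 next to C3 and the methyl-bearing C10 next to C1, so attack of C1 on a gold-bound C2 puts the cation on tertiary C10, the ring-fusion carbon, from which ring B and the C8–O bond follow.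
- Forward: (S)-carvone gives C5 with its isopropenyl group; its C6 is gem-dimethylated (C4) and its C1–C2 bond is cleaved to an aldehyde (C3) and a methyl ketone (C8), which are extended to the alkyne and the E-allylic carbonate. Ring A, ring B and a temporary cyclic carbonate then form in one step.
- Stereochemistry: C5 from (S)-carvone; C10, C9 and C8 from the cascade (trans-fused chair closure, anti addition to the E alkene); C3 from α-face epoxidation and trans-diaxial hydride opening; the Z ester from angelic acid.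

Key step: step 10

Remark: drimane numbering is used (C1–C10 in the decalin, C11 = CH2O on C9, gem-dimethyl on C4); the target is read as the 3α-angelate 8α-ol of the 5α-H, 9α-H, 10β-methyl series, and (S)-(+)-carvone, umbelliferone and angelic acid are taken as purchasable.

**Step 1**
Reactants: 1 (S)-(+)-carvone
Product: 2 (5S)-2,6-dimethyl-5-(prop-1-en-2-yl)cyclohex-2-en-1-one (C6 epimers)
Conditions: LiN(i-Pr)2, THF, −78 °C; MeI, −78 → 0 °C
Reagents that add atoms: iodomethane, CI
Why: Kinetic deprotonation of the enone at the α′ carbon (carvone C6) gives the cross-conjugated lithium enolate, whose C-alkylation by iodomethane (enolate alkylation) installs the first methyl group; the new C6 centre is uncontrolled and is erased in step 2.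

**Step 2**
Reactants: 2 (5S)-2,6-dimethyl-5-(prop-1-en-2-yl)cyclohex-2-en-1-one
Product: 3 (5R)-2,6,6-trimethyl-5-(prop-1-en-2-yl)cyclohex-2-en-1-one
Conditions: LiN(i-Pr)2, THF, −78 °C; MeI, DMPU, −78 °C → rt
Reagents that add atoms: iodomethane, CI
Why: A second kinetic α′-enolate alkylation at the same carbon, the only enolisable α position, completes the gem-dimethyl group that becomes C4 of the target and creates no stereocentre (the descriptor changes only through the priority rules).

**Step 3**
Reactants: 3 (5R)-2,6,6-trimethyl-5-(prop-1-en-2-yl)cyclohex-2-en-1-one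
Product: 5 (5R)-2-hydroxy-2,6,6-trimethyl-5-(prop-1-en-2-yl)cyclohexan-1-one (C2 epimers), via lithium enolate 4 (not isolated)
Conditions: LiBH(s-Bu)3, THF, −78 °C; then 2-(phenylsulfonyl)-3-phenyloxaziridine, −78 → 0 °C; H2O
Reagents that add atoms: 2-(phenylsulfonyl)-3-phenyloxaziridine, O=S(=O)(N1OC1c1ccccc1)c1ccccc1; lithium tri-sec-butylborohydride, [Li+].CCC(C)[BH-](C(C)CC)C(C)CC (lithium of intermediate 4 only)
Why: Conjugate hydride addition to the β-unsubstituted enone (1,4-reduction) gives the regiodefined enolate 4, which the N-sulfonyloxaziridine hydroxylates at C2 (enolate oxidation); the configuration of the new carbinol carbon is irrelevant because it becomes the C8 ketone in step 5.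

**Step 4**
Reactants: 5 (5R)-2-hydroxy-2,6,6-trimethyl-5-(prop-1-en-2-yl)cyclohexan-1-one
Product: 6 (4R)-1,3,3-trimethyl-4-(prop-1-en-2-yl)cyclohexane-1,2-diol (diastereomers at C1 and C2)
Conditions: LiAlH4, Et2O, 0 °C → reflux; H2O
Reagents that add atoms: none
Why: Hydride reduction of the hindered ketone gives the vicinal diol needed for glycol cleavage, and both diastereomers at the two carbinol carbons serve equally.

**Step 5**
Reactants: 6 (4R)-1,3,3-trimethyl-4-(prop-1-en-2-yl)cyclohexane-1,2-diol
Product: 7 (3R)-2,2-dimethyl-6-oxo-3-(prop-1-en-2-yl)heptanal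
Conditions: NaIO4, THF/H2O, 0 °C → rt; used crude
Reagents that add atoms: none
Why: Periodate glycol cleavage opens the ring between the two carbinol carbons and gives the non-enolisable aldehyde (C3) and the methyl ketone (C8); the C5 stereocentre is α to neither carbonyl group and cannot epimerise.

**Step 6**
Reactants: 7 (3R)-2,2-dimethyl-6-oxo-3-(prop-1-en-2-yl)heptanal
Product: 8 (5R)-6,6-dimethyl-5-(prop-1-en-2-yl)oct-7-yn-2-one
Conditions: dimethyl (1-diazo-2-oxopropyl)phosphonate, K2CO3, MeOH, 0 °C → rt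
Reagents that add atoms: dimethyl (1-diazo-2-oxopropyl)phosphonate, CC(=O)C(=[N+]=[N-])P(=O)(OC)OC
Why: The Ohira–Bestmann (Seyferth–Gilbert) homologation converts the aldehyde into the terminal alkyne and supplies C2, while the ketone should not react with the diazophosphonate anion under these mild conditions.

**Step 7**
Reactants: 8 (5R)-6,6-dimethyl-5-(prop-1-en-2-yl)oct-7-yn-2-one
Product: 9 ethyl (2E,6R)-3,7,7-trimethyl-6-(prop-1-en-2-yl)non-2-en-8-ynoate
Conditions: (EtO)2P(O)CH2CO2Et, NaH, THF, 0 → 50 °C; E isomer separated by chromatography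
Reagents that add atoms: triethyl phosphonoacetate, CCOC(=O)CP(=O)(OCC)OCC
Why: Horner–Wadsworth–Emmons olefination of the methyl ketone should give mainly the E trisubstituted enoate, the geometry that later fixes C8 and C9; the minor Z isomer would be removed by chromatography.

**Step 8**
Reactants: 9 ethyl (2E,6R)-3,7,7-trimethyl-6-(prop-1-en-2-yl)non-2-en-8-ynoate
Product: 10 (2E,6R)-3,7,7-trimethyl-6-(prop-1-en-2-yl)non-2-en-8-yn-1-ol
Conditions: i-Bu2AlH, CH2Cl2, −78 °C; aq. KNaC4H4O6 (potassium sodium tartrate)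
Reagents that add atoms: none
Why: 1,2-Reduction of the conjugated ester by the aluminium hydride gives the allylic alcohol without touching the alkyne or the alkenes.

**Step 9**
Reactants: 10 (2E,6R)-3,7,7-trimethyl-6-(prop-1-en-2-yl)non-2-en-8-yn-1-ol
Product: 11 tert-butyl (2E,6R)-3,7,7-trimethyl-6-(prop-1-en-2-yl)non-2-en-8-yn-1-yl carbonate
Conditions: Boc2O, DMAP (0.1 equiv), MeCN, rt
Reagents that add atoms: di-tert-butyl dicarbonate, CC(C)(C)OC(=O)OC(=O)OC(C)(C)C
Why: O-Acylation of the primary allylic alcohol with the dicarbonate installs the tert-butyl carbonate, the internal oxygen nucleophile that will end the cascade.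

**Step 10**
Reactants: 11 tert-butyl (2E,6R)-3,7,7-trimethyl-6-(prop-1-en-2-yl)non-2-en-8-yn-1-yl carbonate
Product: 12 drim-2-ene-8α,11-diyl carbonate (cyclic carbonate; 5α-H, 9α-H, 10β-CH3, 8β-CH3)
Conditions: [(2-biphenylyl)(t-Bu)2P]Au(NCMe)SbF6 (3 mol %), dry CH2Cl2, −20 °C → rt
Reagents that add atoms: none
Why: The cationic monovalent-gold complex binds the terminal alkyne C2≡C3 and the isopropenyl carbon C1 attacks C2 (6-endo-dig, closing ring A), which puts the positive charge on tertiary C10 and gold on C3; C9 of the E alkene C8=C9 then adds to C10 in a chair-like 6-endo-trig closure of ring B, the carbonate carbonyl oxygen captures the tertiary C8 cation in a six-membered ring with loss of isobutene, and the proton so released cleaves the C3–Au bond. The closest known reaction type is the gold-catalysed 6-endo-dig cycloisomerisation of 1,5-enynes that carry a 1,1-disubstituted alkene with interception of the tertiary cation, joined to alkyne-initiated polyene cyclisation and to tert-butyl carbonate termination of cation–olefin cascades. C10 is set by the existing C5 centre: the ring B chair that keeps the quaternary C4 equatorial delivers C9 anti to the C5–C4 bond and away from the axial C4 methyl group, so the C10 methyl ends trans to H5 (trans-decalin), as in acid cyclisations of monocyclic α-cyclogeranyl-type cations. C9 and C8 follow from the E geometry and anti addition of C10 and oxygen across the alkene, which places CH2O on C9 and oxygen on C8 both equatorial (9β, 8α) and the C8 methyl axial. The step needs attack through C1 on the terminal alkyne carbon and not on the internal one, and by the near alkene and not the remote one: cation stability at C10, the 5-endo-trig geometry that the alternative closure would demand, and the six- against eight-membered ring size secure this.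

**Step 11**
Reactants: 12 drim-2-ene-8α,11-diyl carbonate
Product: 13 2α,3α-epoxydrimane-8α,11-diyl carbonate
Conditions: mCPBA, NaHCO3, CH2Cl2, 0 °C
Reagents that add atoms: 3-chloroperbenzoic acid, OOC(=O)c1cccc(Cl)c1
Why: Peracid epoxidation (Prilezhaev reaction) should occur on the α face of the C2=C3 alkene because the β face is screened by the axial methyl groups on C4 and C10, which sets the 2α,3α-epoxide.

**Step 12**
Reactants: 13 2α,3α-epoxydrimane-8α,11-diyl carbonate
Product: 14 drimane-3α,8α,11-triol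
Conditions: LiAlH4, THF, reflux; H2O
Reagents that add atoms: none
Why: Hydride opens the epoxide in the trans-diaxial sense at C2, the carbon that is not neopentylic, which leaves the axial 3α-hydroxyl (SN2 epoxide reduction), and the same reagent reduces the cyclic carbonate to the 8α,11-diol and methanol.

**Step 13**
Reactants: 14 drimane-3α,8α,11-triol; 15 umbelliferone (7-hydroxy-2H-chromen-2-one)
Product: 16 7-[(3α,8α-dihydroxydriman-11-yl)oxy]-2H-chromen-2-one
Conditions: PPh3, DIAD, THF, 0 → 40 °C
Reagents that add atoms: none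
Why: Mitsunobu etherification activates the primary C11 hydroxyl in preference to the hindered axial secondary and the tertiary hydroxyl, and the acidic phenol displaces the oxyphosphonium group; no stereocentre is touched.

**Step 14**
Reactants: 16 7-[(3α,8α-dihydroxydriman-11-yl)oxy]-2H-chromen-2-one; 17 angelic acid ((2Z)-2-methylbut-2-enoic acid)
Product: 19 (2R,4aS,5S,6R,8aR)-6-hydroxy-1,1,4a,6-tetramethyl-5-{[(2-oxo-2H-chromen-7-yl)oxy]methyl}decahydronaphthalen-2-yl (2Z)-2-methylbut-2-enoate (target), via mixed anhydride 18 (not isolated)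
Conditions: 17, 2,4,6-trichlorobenzoyl chloride, Et3N, toluene, rt; then 16, toluene, 80 °C
Reagents that add atoms: 2,4,6-trichlorobenzoyl chloride, O=C(Cl)c1c(Cl)cc(Cl)cc1Cl (in intermediate 18 only)
Why: Mixed-anhydride (Yamaguchi-type) esterification run without a nucleophilic catalyst acylates the secondary 3α-hydroxyl, not the tertiary 8α-hydroxyl, and avoids the addition–elimination pathway that would isomerise the Z acid to the tiglate.

**Compound list**
1 | (S)-(+)-carvone | CC1=CC[C@@H](CC1=O)C(C)=C | starting material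
2 | (5S)-2,6-dimethyl-5-(prop-1-en-2-yl)cyclohex-2-en-1-one (C6 epimers) | CC1=CC[C@@H](C(C)C1=O)C(C)=C | intermediate
3 | (5R)-2,6,6-trimethyl-5-(prop-1-en-2-yl)cyclohex-2-en-1-one | CC1=CC[C@@H](C(C)(C)C1=O)C(C)=C | intermediate
4 | lithium enolate of (5R)-2,6,6-trimethyl-5-(prop-1-en-2-yl)cyclohexanone | [Li+].[O-]C1=C(C)CC[C@H](C(C)=C)C1(C)C | intermediate
5 | (5R)-2-hydroxy-2,6,6-trimethyl-5-(prop-1-en-2-yl)cyclohexan-1-one (C2 epimers) | CC1(O)CC[C@@H](C(C)(C)C1=O)C(C)=C | intermediate
6 | (4R)-1,3,3-trimethyl-4-(prop-1-en-2-yl)cyclohexane-1,2-diol (diastereomers) | CC1(O)CC[C@@H](C(C)(C)C1O)C(C)=C | intermediate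
7 | (3R)-2,2-dimethyl-6-oxo-3-(prop-1-en-2-yl)heptanal | O=CC(C)(C)[C@H](CCC(C)=O)C(C)=C | intermediate
8 | (5R)-6,6-dimethyl-5-(prop-1-en-2-yl)oct-7-yn-2-one | C#CC(C)(C)[C@H](CCC(C)=O)C(C)=C | intermediate
9 | ethyl (2E,6R)-3,7,7-trimethyl-6-(prop-1-en-2-yl)non-2-en-8-ynoate | C#CC(C)(C)[C@H](CC/C(C)=C/C(=O)OCC)C(C)=C | intermediate
10 | (2E,6R)-3,7,7-trimethyl-6-(prop-1-en-2-yl)non-2-en-8-yn-1-ol | C#CC(C)(C)[C@H](CC/C(C)=C/CO)C(C)=C | intermediate
11 | tert-butyl (2E,6R)-3,7,7-trimethyl-6-(prop-1-en-2-yl)non-2-en-8-yn-1-yl carbonate | C#CC(C)(C)[C@H](CC/C(C)=C/COC(=O)OC(C)(C)C)C(C)=C | intermediate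
12 | drim-2-ene-8α,11-diyl carbonate | C1=CC[C@]2(C)[C@@H](COC(=O)O3)[C@@]3(C)CC[C@H]2C1(C)C | intermediate
13 | 2α,3α-epoxydrimane-8α,11-diyl carbonate | O1[C@@H]2[C@H]1C[C@]3(C)[C@@H](COC(=O)O4)[C@@]4(C)CC[C@H]3C2(C)C | intermediate
14 | drimane-3α,8α,11-triol | O[C@@H]1CC[C@]2(C)[C@@H](CO)[C@](C)(O)CC[C@H]2C1(C)C | intermediate
15 | umbelliferone (7-hydroxy-2H-chromen-2-one) | Oc1ccc2ccc(=O)oc2c1 | starting material
16 | 7-[(3α,8α-dihydroxydriman-11-yl)oxy]-2H-chromen-2-one | O[C@@H]1CC[C@]2(C)[C@@H](COc3ccc4ccc(=O)oc4c3)[C@](C)(O)CC[C@H]2C1(C)C | intermediate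
17 | angelic acid ((2Z)-2-methylbut-2-enoic acid) | C/C=C(/C)C(=O)O | starting material
18 | (2Z)-2-methylbut-2-enoic 2,4,6-trichlorobenzoic anhydride | C/C=C(/C)C(=O)OC(=O)c1c(Cl)cc(Cl)cc1Cl | intermediate
19 | 3α-angeloyloxy-8α-hydroxydriman-11-yl umbelliferyl ether, (2R,4aS,5S,6R,8aR)-6-hydroxy-1,1,4a,6-tetramethyl-5-{[(2-oxo-2H-chromen-7-yl)oxy]methyl}decahydronaphthalen-2-yl (2Z)-2-methylbut-2-enoate | C/C=C(/C)C(=O)O[C@@H]1CC[C@]2(C)[C@@H](COc3ccc4ccc(=O)oc4c3)[C@](C)(O)CC[C@H]2C1(C)C | target

**Step count and risks**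
Total steps: 14. Longest linear sequence: 14 steps, from (S)-carvone 1 to 19.

Steps most likely to fail:

Step 10. The C10 cation may lose a proton or take a hydride from C5 before ring B closes, ring B may close on the other face of C10 (cis fusion), or the C8 cation may eliminate in place of carbonate capture. The fallback uses the known Lewis-acid cyclisation of an unsaturated α-diazoketone, in which C2 comes from diazomethane and C3 arrives as a ketone; it sets out from 5 and comes back at 14. α-Ketol 5 would be cleaved with NaIO4 in aqueous THF to (3R)-2,2-dimethyl-6-oxo-3-(prop-1-en-2-yl)heptanoic acid F1. Olefination with (EtO)2P(O)CH2CO2Et and excess NaH would give (3R,6E)-8-ethoxy-2,2,6-trimethyl-8-oxo-3-(prop-1-en-2-yl)oct-6-enoic acid F2. i-Bu2AlH at −78 °C would reduce the ester to (3R,6E)-8-hydroxy-2,2,6-trimethyl-3-(prop-1-en-2-yl)oct-6-enoic acid F3, and Ac2O in pyridine would give (3R,6E)-8-acetoxy-2,2,6-trimethyl-3-(prop-1-en-2-yl)oct-6-enoic acid F4. (COCl)2 would give (3R,6E)-8-acetoxy-2,2,6-trimethyl-3-(prop-1-en-2-yl)oct-6-enoyl chloride F5, and CH2N2 would give (2E,6R)-9-diazo-3,7,7-trimethyl-8-oxo-6-(prop-1-en-2-yl)non-2-en-1-yl acetate F6. BF3·OEt2 in CH2Cl2 at low temperature should then effect the same C1-to-C2 closure with N2 as leaving group, relay through C8=C9 and capture of the C8 cation by the acetate carbonyl, so that aqueous work-up gives 8α-hydroxy-3-oxodriman-11-yl acetate F7. LiBH(s-Bu)3 would reduce the 3-ketone from the equatorial side to 3α,8α-dihydroxydriman-11-yl acetate F8, and K2CO3 in MeOH would remove the acetate to give triol 14.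

Step 12. Hydride delivery to the 2β-axial position between the two axial methyl groups may be slow, and forcing may bring Lewis-acid-induced rearrangement of the epoxide. The fallback avoids substitution at C2; it sets out from 12 and comes back at 14. Dihydroxylation of 12 with catalytic OsO4 and NMO on the open α face would give 2α,3α-dihydroxydrimane-8α,11-diyl carbonate F9. 1,1′-Thiocarbonyldiimidazole should acylate the equatorial 2-hydroxyl selectively to 3α-hydroxy-2α-[(1H-imidazol-1-ylcarbonothioyl)oxy]drimane-8α,11-diyl carbonate F10. Barton–McCombie deoxygenation (Bu3SnH, AIBN, toluene, reflux) would give 3α-hydroxydrimane-8α,11-diyl carbonate F11, and K2CO3 in MeOH would cleave the cyclic carbonate to 14.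

Step 14. The axial, neopentyl-type 3α-hydroxyl may react slowly, and the activated angelate may isomerise from Z to E. The fallback builds the Z alkene on the molecule; it sets out from 16 and comes back at 19. Esterification of 16 with 2-[bis(2,2,2-trifluoroethoxy)phosphoryl]propanoic acid (DCC, DMAP, CH2Cl2), an acid with no alkene to isomerise, would give 7-{[3α-({2-[bis(2,2,2-trifluoroethoxy)phosphoryl]propanoyl}oxy)-8α-hydroxydriman-11-yl]oxy}-2H-chromen-2-one F12. Z-selective Still–Gennari olefination (KN(SiMe3)2, 18-crown-6, THF, −78 °C, then acetaldehyde) should then give 19.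

**Further compounds**
F1 | step 10 | (3R)-2,2-dimethyl-6-oxo-3-(prop-1-en-2-yl)heptanoic acid | OC(=O)C(C)(C)[C@H](CCC(C)=O)C(C)=C
F2 | step 10 | (3R,6E)-8-ethoxy-2,2,6-trimethyl-8-oxo-3-(prop-1-en-2-yl)oct-6-enoic acid | OC(=O)C(C)(C)[C@H](CC/C(C)=C/C(=O)OCC)C(C)=C
F3 | step 10 | (3R,6E)-8-hydroxy-2,2,6-trimethyl-3-(prop-1-en-2-yl)oct-6-enoic acid | OC(=O)C(C)(C)[C@H](CC/C(C)=C/CO)C(C)=C
F4 | step 10 | (3R,6E)-8-acetoxy-2,2,6-trimethyl-3-(prop-1-en-2-yl)oct-6-enoic acid | OC(=O)C(C)(C)[C@H](CC/C(C)=C/COC(C)=O)C(C)=C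
F5 | step 10 | (3R,6E)-8-acetoxy-2,2,6-trimethyl-3-(prop-1-en-2-yl)oct-6-enoyl chloride | ClC(=O)C(C)(C)[C@H](CC/C(C)=C/COC(C)=O)C(C)=C
F6 | step 10 | (2E,6R)-9-diazo-3,7,7-trimethyl-8-oxo-6-(prop-1-en-2-yl)non-2-en-1-yl acetate | [N-]=[N+]=CC(=O)C(C)(C)[C@H](CC/C(C)=C/COC(C)=O)C(C)=C
F7 | step 10 | 8α-hydroxy-3-oxodriman-11-yl acetate | O=C1CC[C@]2(C)[C@@H](COC(C)=O)[C@](C)(O)CC[C@H]2C1(C)C
F8 | step 10 | 3α,8α-dihydroxydriman-11-yl acetate | O[C@@H]1CC[C@]2(C)[C@@H](COC(C)=O)[C@](C)(O)CC[C@H]2C1(C)C
F9 | step 12 | 2α,3α-dihydroxydrimane-8α,11-diyl carbonate | O[C@@H]1[C@H](O)C[C@]2(C)[C@@H](COC(=O)O3)[C@@]3(C)CC[C@H]2C1(C)C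
F10 | step 12 | 3α-hydroxy-2α-[(1H-imidazol-1-ylcarbonothioyl)oxy]drimane-8α,11-diyl carbonate | O[C@@H]1[C@H](OC(=S)n4ccnc4)C[C@]2(C)[C@@H](COC(=O)O3)[C@@]3(C)CC[C@H]2C1(C)C
F11 | step 12 | 3α-hydroxydrimane-8α,11-diyl carbonate | O[C@@H]1CC[C@]2(C)[C@@H](COC(=O)O3)[C@@]3(C)CC[C@H]2C1(C)C
F12 | step 14 | 7-{[3α-({2-[bis(2,2,2-trifluoroethoxy)phosphoryl]propanoyl}oxy)-8α-hydroxydriman-11-yl]oxy}-2H-chromen-2-one | CC(C(=O)O[C@@H]1CC[C@]2(C)[C@@H](COc3ccc4ccc(=O)oc4c3)[C@](C)(O)CC[C@H]2C1(C)C)P(=O)(OCC(F)(F)F)OCC(F)(F)F
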